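**Plan**

- Retrosynthesis: the two phenolic silyl ethers and the 5‑O‑methyl group are removed first. Ring A is then cut at C4a–C5, C5–C6 and C7–C8 (benzannulation) into a pyranon‑2‑yl diazomethyl ketone and 1‑(triisopropylsiloxy)propyne. Last, the C3–C1' biaryl bond is cut (Suzuki) and C8 is traced back to the CH2OH carbon of kojic acid.
- Enabling feature: the C4a–C8a fusion bond of ring A is the C2=C3 double bond of a 4‑pyranone, so ring C (O1, C2–H, C3–aryl, C4=O) is kojic acid itself. C8(H), C7(O), C6(Me) and C5(O) map one‑to‑one onto a ketene CH, the two carbons of a 1‑siloxypropyne and a ketene carbonyl.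
- Forward: ring C is bought as kojic acid and ring B is attached to pyranone C5 (the later C3) by Suzuki coupling. The hydroxymethyl arm is taken through an acetyl group to a diazomethyl ketone, and ring A is built last in one operation. O‑Methylation of the 5‑OH and removal of both silyl groups finish the synthesis.
- Stereochemistry: the target has no stereocentre. The racemic carbinol of the chain extension and the sp3 carbons of the cyclobutenone and cyclohexadienone intermediates are erased by oxidation, ring opening and aromatisation.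

Key step: step 10

Remark: Ar stands for 3,5‑dimethoxy‑4‑(triisopropylsilyloxy)phenyl; enolate, alkoxide and phenoxide salts that are quenched or captured in the same operation are counted with their neutral numbered compound.

**Route**

Step 1
Reactants: 1 kojic acid (5‑hydroxy‑2‑(hydroxymethyl)‑4H‑pyran‑4‑one)
Product: 2 6‑(hydroxymethyl)‑4‑oxo‑4H‑pyran‑3‑yl trifluoromethanesulfonate (kojic acid 5‑triflate)
Conditions: PhNTf2 (1.05 equiv), Et3N (1.2 equiv), MeCN, 0 °C to rt
Reagents that add atoms: N‑phenylbis(trifluoromethanesulfonimide), O=S(=O)(N(c1ccccc1)S(=O)(=O)C(F)(F)F)C(F)(F)F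
Why: Chemoselective O‑triflation: only the enolic 5‑OH (a vinylogous acid) is deprotonated by Et3N, and N‑phenyltriflimide sulfonylates such phenoxide‑type oxygens while leaving a neutral primary alcohol untouched, so the enol triflate should form without protection of the CH2OH group.

Step 2
Reactants: 3 4‑bromo‑2,6‑dimethoxyphenol
Product: 4 (4‑bromo‑2,6‑dimethoxyphenoxy)triisopropylsilane
Conditions: TIPSOTf (1.2 equiv), 2,6‑lutidine (1.5 equiv), CH2Cl2, 0 °C to rt
Reagents that add atoms: triisopropylsilyl triflate, CC(C)[Si](OS(=O)(=O)C(F)(F)F)(C(C)C)C(C)C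
Why: O‑Silylation of a hindered phenol with a silyl triflate and 2,6‑lutidine; the bulky TIPS ether, shielded by the two ortho methoxy groups, should survive the basic, organometallic and photochemical steps and fall together with the 7‑O‑silyl group at the end.

Step 3
Reactants: 4 (4‑bromo‑2,6‑dimethoxyphenoxy)triisopropylsilane
Product: 5 [2,6‑dimethoxy‑4‑(4,4,5,5‑tetramethyl‑1,3,2‑dioxaborolan‑2‑yl)phenoxy]triisopropylsilane
Conditions: B2pin2 (1.2 equiv), PdCl2(dppf) (3 mol %), KOAc (3 equiv), 1,4‑dioxane, 90 °C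
Reagents that add atoms: bis(pinacolato)diboron, CC1(C)OB(B2OC(C)(C)C(C)(C)O2)OC1(C)C
Why: Miyaura borylation of an electron‑rich aryl bromide; KOAc is too weak a base to cleave the aryl silyl ether or to promote Suzuki homocoupling of the product.

Step 4
Reactants: 2 kojic acid 5‑triflate; 5 TIPS‑protected syringyl pinacol boronate
Product: 6 2‑(hydroxymethyl)‑5‑Ar‑4H‑pyran‑4‑one
Conditions: PdCl2(dppf) (5 mol %), K3PO4 (2 equiv), H2O (5 equiv), 1,4‑dioxane, 80 °C
Reagents that add atoms: none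
Why: Suzuki–Miyaura coupling: the enol triflate of the electron‑poor pyranone adds readily to zerovalent palladium, the phosphate base with only a few equivalents of water activates the boronate without hydrolysing the triflate or the aryl silyl ether, and the free primary alcohol is tolerated.

Step 5
Reactants: 6 2‑(hydroxymethyl)‑5‑Ar‑4H‑pyran‑4‑one
Product: 7 5‑Ar‑4‑oxo‑4H‑pyran‑2‑carbaldehyde
Conditions: activated MnO2 (10 equiv), CH2Cl2, rt
Reagents that add atoms: none
Why: Selective oxidation of an allylic‑type alcohol with activated MnO2, which stops at the aldehyde and is established for 2‑hydroxymethyl‑4‑pyranones of the kojic acid family.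

Step 6
Reactants: 7 5‑Ar‑4‑oxo‑4H‑pyran‑2‑carbaldehyde
Product: 8 2‑(1‑hydroxyethyl)‑5‑Ar‑4H‑pyran‑4‑one (racemic)
Conditions: MeMgBr (1.1 equiv), THF, −78 °C; aq NH4Cl
Reagents that add atoms: methylmagnesium bromide, C[Mg]Br
Why: Grignard 1,2‑addition: at −78 °C the aldehyde is far more electrophilic than the vinylogous‑ester carbonyl or the C6 Michael position of the pyranone; the new carbinol stereocentre forms as a racemate, which is immaterial because it is oxidised in the next step.

Step 7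
Reactants: 8 2‑(1‑hydroxyethyl)‑5‑Ar‑4H‑pyran‑4‑one
Product: 9 2‑acetyl‑5‑Ar‑4H‑pyran‑4‑one
Conditions: Dess–Martin periodinane (1.2 equiv), CH2Cl2, rt
Reagents that add atoms: none
Why: Dess–Martin oxidation of a secondary alcohol to the ketone under neutral, non‑aqueous conditions that leave the pyranone and the aryl silyl ether untouched and remove the only stereocentre.

Step 8
Reactants: 9 2‑acetyl‑5‑Ar‑4H‑pyran‑4‑one
Product: 11 2‑(2‑diazoacetyl)‑5‑Ar‑4H‑pyran‑4‑one, via trifluoroacetyl diketone 10 (not isolated)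
Conditions: LiN(SiMe3)2 (1.1 equiv), THF, −78 °C; CF3CO2CH2CF3 (1.2 equiv); aq HCl work‑up; then MsN3 (1.5 equiv), Et3N (1.5 equiv), H2O (1 equiv), MeCN, rt
Reagents that add atoms: mesyl azide, CS(=O)(=O)N=[N+]=[N-] (supplies the two diazo nitrogens); 2,2,2‑trifluoroethyl trifluoroacetate, O=C(OCC(F)(F)F)C(F)(F)F (its CF3CO group is carried only by 10 and is lost again)
Why: Detrifluoroacetylative diazo transfer (a Regitz‑type diazo transfer to an activated 1,3‑dicarbonyl): the acetyl CH3 is the only enolisable position, its lithium enolate is trifluoroacetylated to 10, and mesyl azide then transfers N2 with loss of the trifluoroacetyl group as the N‑acylsulfonamide, a sequence established for aryl and alkenyl methyl ketones that avoids exposing the pyranone to diazomethane.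

Step 9
Reactants: 12 propyne
Product: 15 triisopropyl(prop‑1‑yn‑1‑yloxy)silane (1‑(triisopropylsiloxy)propyne), via lithium propynide 13 (not isolated), via lithium propynolate 14 (not isolated)
Conditions: LiN(SiMe3)2, THF, −78 °C; cannulate into LiOOt‑Bu (from t‑BuOOH and LiN(SiMe3)2, THF, −78 °C), then 0 °C; TIPSOTf, −78 °C to rt
Reagents that add atoms: tert‑butyl hydroperoxide, CC(C)(C)OO (the oxygen atom, delivered as its lithium salt); triisopropylsilyl triflate, CC(C)[Si](OS(=O)(=O)C(F)(F)F)(C(C)C)C(C)C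
Why: Oxidation of a lithium acetylide by lithium tert‑butyl peroxide (electrophilic oxygen transfer) gives the lithium ynolate 14, and the bulky silyl triflate traps it on oxygen to give the siloxyalkyne instead of the C‑silyl ketene, as established for TIPS ynol ethers of terminal alkynes.

Step 10
Reactants: 11 2‑(2‑diazoacetyl)‑5‑Ar‑4H‑pyran‑4‑one; 15 1‑(triisopropylsiloxy)propyne
Product: 20 5‑hydroxy‑6‑methyl‑7‑(triisopropylsilyloxy)‑3‑Ar‑4H‑chromen‑4‑one, via pyranonylketene 16 (not isolated), via cyclobutenone 17 (not isolated), via dienylketene 18 (not isolated), via cyclohexadienone 19 (not isolated)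
Conditions: 15 (2.5 equiv), hν (Pyrex‑filtered medium‑pressure Hg lamp or 390 nm LED, batch or flow), degassed toluene, rt; then 110 °C
Reagents that add atoms: none
Why: Irradiation of the long‑wavelength diazo band triggers a photochemical Wolff rearrangement in which N2 leaves and the pyranonyl group migrates, so the diazo carbon becomes C8 and the former ketone carbon becomes the ketene carbon (the later C5 with its oxygen) of 16, which is captured by the polarised ynol ether 15 in a regioselective [2+2] cycloaddition (C5–C6 and C7–C8 bonds, methyl‑bearing carbon to the ketene carbon) to give 17. On heating, 17 undergoes reversible 4π‑electrocyclic opening (cleaving the old ketene C=C, C5–C8) to the dienylketene 18, and ring A then closes by a thermal disrotatory 6π‑electrocyclisation of this carbon triene, the ketene carbon bonding to pyranone C3 (the C4a–C5 bond, six‑membered carbocycle), after which enolisation of 19 gives the aromatic phenol 20. The sequence is the second‑generation Danheiser benzannulation, whose scope covers cycloalkenyl, aryl and heteroaryl diazomethyl ketones with (triisopropylsiloxy)alkynes; the pyranonyl ketone is a further heterocyclic example of that family. No stereocentre is created that persists, since the sp3 carbons of 17 and 19 disappear on ring opening and aromatisation. The step must deliver 6‑methyl rather than 8‑methyl and must tell the 5‑O from the 7‑O: the donor polarisation of the siloxyalkyne fixes the orientation of the [2+2] step, closure is possible only at C3 because the other neighbour of pyranone C2 is the ring oxygen, and the two oxygens emerge already different, as free chelated 5‑OH and 7‑OTIPS. The weakly aromatic 4‑pyranone offers an electron‑rich enol‑ether β‑carbon (C3) for the closure, light above about 350 nm should leave its own chromophore largely unexcited, and 11 carries no free OH that could trap the ketene.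

Step 11
Reactants: 20 5‑hydroxy‑6‑methyl‑7‑(triisopropylsilyloxy)‑3‑Ar‑4H‑chromen‑4‑one
Product: 21 5‑methoxy‑6‑methyl‑7‑(triisopropylsilyloxy)‑3‑Ar‑4H‑chromen‑4‑one
Conditions: KN(SiMe3)2 (1.05 equiv), toluene, −78 °C; MeOTf (1.2 equiv), −78 to 0 °C
Reagents that add atoms: methyl triflate, COS(=O)(=O)C(F)(F)F
Why: Williamson‑type O‑methylation of the only free OH: the pre‑formed potassium phenoxide and the very reactive methyl triflate should overcome the hydrogen bond to C4=O at low temperature, while the absence of water, alkoxide, carbonate and fluoride should leave both aryl TIPS ethers in place.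

Step 12
Reactants: 21 5‑methoxy‑6‑methyl‑7‑(triisopropylsilyloxy)‑3‑Ar‑4H‑chromen‑4‑one
Product: 22 7‑hydroxy‑3‑(4‑hydroxy‑3,5‑dimethoxyphenyl)‑5‑methoxy‑6‑methyl‑4H‑chromen‑4‑one (CNP0425497.0)
Conditions: Bu4NF (2.5 equiv), AcOH (2.5 equiv), THF, 0 °C to rt
Reagents that add atoms: none
Why: Fluoride‑induced cleavage of both aryl silyl ethers; acetic acid buffering keeps the medium from becoming basic enough to open ring C, and no boron or aluminium Lewis acid is present that would cleave the peri 5‑OMe.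

**Compound list**

1 | kojic acid, 5‑hydroxy‑2‑(hydroxymethyl)‑4H‑pyran‑4‑one | OCc1cc(=O)c(O)co1 | starting material
2 | 6‑(hydroxymethyl)‑4‑oxo‑4H‑pyran‑3‑yl trifluoromethanesulfonate | OCc1cc(=O)c(OS(=O)(=O)C(F)(F)F)co1 | intermediate
3 | 4‑bromo‑2,6‑dimethoxyphenol | COc1cc(Br)cc(OC)c1O | starting material
4 | (4‑bromo‑2,6‑dimethoxyphenoxy)triisopropylsilane | COc1cc(Br)cc(OC)c1O[Si](C(C)C)(C(C)C)C(C)C | intermediate
5 | [2,6‑dimethoxy‑4‑(4,4,5,5‑tetramethyl‑1,3,2‑dioxaborolan‑2‑yl)phenoxy]triisopropylsilane | COc1cc(B2OC(C)(C)C(C)(C)O2)cc(OC)c1O[Si](C(C)C)(C(C)C)C(C)C | intermediate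
6 | 5‑[3,5‑dimethoxy‑4‑(triisopropylsilyloxy)phenyl]‑2‑(hydroxymethyl)‑4H‑pyran‑4‑one | OCc1cc(=O)c(-c2cc(OC)c(O[Si](C(C)C)(C(C)C)C(C)C)c(OC)c2)co1 | intermediate
7 | 5‑[3,5‑dimethoxy‑4‑(triisopropylsilyloxy)phenyl]‑4‑oxo‑4H‑pyran‑2‑carbaldehyde | O=Cc1cc(=O)c(-c2cc(OC)c(O[Si](C(C)C)(C(C)C)C(C)C)c(OC)c2)co1 | intermediate
8 | 5‑[3,5‑dimethoxy‑4‑(triisopropylsilyloxy)phenyl]‑2‑(1‑hydroxyethyl)‑4H‑pyran‑4‑one, racemic | CC(O)c1cc(=O)c(-c2cc(OC)c(O[Si](C(C)C)(C(C)C)C(C)C)c(OC)c2)co1 | intermediate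
9 | 2‑acetyl‑5‑[3,5‑dimethoxy‑4‑(triisopropylsilyloxy)phenyl]‑4H‑pyran‑4‑one | CC(=O)c1cc(=O)c(-c2cc(OC)c(O[Si](C(C)C)(C(C)C)C(C)C)c(OC)c2)co1 | intermediate
10 | 4,4,4‑trifluoro‑1‑{5‑[3,5‑dimethoxy‑4‑(triisopropylsilyloxy)phenyl]‑4‑oxo‑4H‑pyran‑2‑yl}butane‑1,3‑dione (formed in the flask) | O=C(CC(=O)C(F)(F)F)c1cc(=O)c(-c2cc(OC)c(O[Si](C(C)C)(C(C)C)C(C)C)c(OC)c2)co1 | intermediate
11 | 2‑(2‑diazoacetyl)‑5‑[3,5‑dimethoxy‑4‑(triisopropylsilyloxy)phenyl]‑4H‑pyran‑4‑one | [N-]=[N+]=CC(=O)c1cc(=O)c(-c2cc(OC)c(O[Si](C(C)C)(C(C)C)C(C)C)c(OC)c2)co1 | intermediate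
12 | propyne | CC#C | starting material
13 | lithium propynide, 1‑propynyllithium (formed in the flask) | [Li]C#CC | intermediate
14 | lithium prop‑1‑yn‑1‑olate (formed in the flask) | [Li+].CC#C[O-] | intermediate
15 | triisopropyl(prop‑1‑yn‑1‑yloxy)silane | CC#CO[Si](C(C)C)(C(C)C)C(C)C | intermediate
16 | {5‑[3,5‑dimethoxy‑4‑(triisopropylsilyloxy)phenyl]‑4‑oxo‑4H‑pyran‑2‑yl}ketene (formed in the flask) | O=C=Cc1cc(=O)c(-c2cc(OC)c(O[Si](C(C)C)(C(C)C)C(C)C)c(OC)c2)co1 | intermediate
17 | 2‑methyl‑3‑(triisopropylsilyloxy)‑4‑{5‑[3,5‑dimethoxy‑4‑(triisopropylsilyloxy)phenyl]‑4‑oxo‑4H‑pyran‑2‑yl}cyclobut‑2‑en‑1‑one, racemic (formed in the flask) | CC1=C(O[Si](C(C)C)(C(C)C)C(C)C)C(c2cc(=O)c(-c3cc(OC)c(O[Si](C(C)C)(C(C)C)C(C)C)c(OC)c3)co2)C1=O | intermediate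
18 | (E)‑2‑methyl‑3‑(triisopropylsilyloxy)‑4‑{5‑[3,5‑dimethoxy‑4‑(triisopropylsilyloxy)phenyl]‑4‑oxo‑4H‑pyran‑2‑yl}buta‑1,3‑dien‑1‑one, ketene unit and pyranone cis (formed in the flask) | O=C=C(C)/C(O[Si](C(C)C)(C(C)C)C(C)C)=C\c1cc(=O)c(-c2cc(OC)c(O[Si](C(C)C)(C(C)C)C(C)C)c(OC)c2)co1 | intermediate
19 | 3‑[3,5‑dimethoxy‑4‑(triisopropylsilyloxy)phenyl]‑6‑methyl‑7‑(triisopropylsilyloxy)‑4aH‑chromene‑4,5‑dione, keto tautomer of 20, racemic (formed in the flask) | CC1=C(O[Si](C(C)C)(C(C)C)C(C)C)C=C2OC=C(c3cc(OC)c(O[Si](C(C)C)(C(C)C)C(C)C)c(OC)c3)C(=O)C2C1=O | intermediate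
20 | 3‑[3,5‑dimethoxy‑4‑(triisopropylsilyloxy)phenyl]‑5‑hydroxy‑6‑methyl‑7‑(triisopropylsilyloxy)‑4H‑chromen‑4‑one | Cc1c(O[Si](C(C)C)(C(C)C)C(C)C)cc2occ(-c3cc(OC)c(O[Si](C(C)C)(C(C)C)C(C)C)c(OC)c3)c(=O)c2c1O | intermediate
21 | 3‑[3,5‑dimethoxy‑4‑(triisopropylsilyloxy)phenyl]‑5‑methoxy‑6‑methyl‑7‑(triisopropylsilyloxy)‑4H‑chromen‑4‑one | COc1c(C)c(O[Si](C(C)C)(C(C)C)C(C)C)cc2occ(-c3cc(OC)c(O[Si](C(C)C)(C(C)C)C(C)C)c(OC)c3)c(=O)c12 | intermediate
22 | 7‑hydroxy‑3‑(4‑hydroxy‑3,5‑dimethoxyphenyl)‑5‑methoxy‑6‑methyl‑4H‑chromen‑4‑one (CNP0425497.0) | COc1cc(-c2coc3cc(O)c(C)c(OC)c3c2=O)cc(OC)c1O | target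

**Step count and risks**

Total step count: 12 steps.
Longest linear sequence: 10 steps, from 3 to 22 (steps 2, 3, 4, 5, 6, 7, 8, 10, 11, 12).

Steps most likely to fail:

1. Step 10. The 6π‑closure onto the cross‑conjugated pyranone may be slower than dimerisation or adventitious trapping of the ketene intermediates, and partial excitation of the 3‑aryl‑4‑pyranone chromophore may divert material into ring‑contraction photoproducts. The fallback sets out from boronate 5 and returns at 20; ring A is taken from a symmetric aromatic precursor and ring C is closed classically, so the methyl position is unambiguous. 3,5‑Dimethoxy‑4‑methylphenol F1, a purchased phenol whose two free ortho positions are equivalent, would be C‑acetylated with Ac2O and BF3·OEt2 to 1‑(6‑hydroxy‑2,4‑dimethoxy‑3‑methylphenyl)ethan‑1‑one F2. Condensation with N,N‑dimethylformamide dimethyl acetal would give the enaminone (E)‑3‑(dimethylamino)‑1‑(6‑hydroxy‑2,4‑dimethoxy‑3‑methylphenyl)prop‑2‑en‑1‑one F3, and iodine would cyclise and iodinate it to 3‑iodo‑5,7‑dimethoxy‑6‑methyl‑4H‑chromen‑4‑one F4. BBr3 would cleave both methyl ethers to 5,7‑dihydroxy‑3‑iodo‑6‑methyl‑4H‑chromen‑4‑one F5. TIPSCl and imidazole would silylate only the acidic, non‑chelated 7‑OH to give 5‑hydroxy‑3‑iodo‑6‑methyl‑7‑(triisopropylsilyloxy)‑4H‑chromen‑4‑one F6. Suzuki coupling of F6 with 5 under the conditions of step 4 should then deliver 20, from which steps 11 and 12 follow unchanged.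

2. Step 11. The activated 7‑O‑silyl group may be transferred or lost once the phenoxide is formed, methylation may compete at the C4 carbonyl oxygen, or alkylation of the chelated phenoxide may stay incomplete. The fallback sets out from 20 and returns at 22, replacing the silyl ethers by benzyl ethers that tolerate forcing methylation. Both silyl groups would be removed with Bu4NF and AcOH to give 5,7‑dihydroxy‑3‑(4‑hydroxy‑3,5‑dimethoxyphenyl)‑6‑methyl‑4H‑chromen‑4‑one F7. Benzyl bromide and K2CO3 in acetone would etherify the 7‑OH and 4'‑OH but not the chelated 5‑OH, giving 7‑(benzyloxy)‑3‑[4‑(benzyloxy)‑3,5‑dimethoxyphenyl]‑5‑hydroxy‑6‑methyl‑4H‑chromen‑4‑one F8. Dimethyl sulfate and K2CO3 in refluxing acetone would then methylate the 5‑OH to 7‑(benzyloxy)‑3‑[4‑(benzyloxy)‑3,5‑dimethoxyphenyl]‑5‑methoxy‑6‑methyl‑4H‑chromen‑4‑one F9, and brief hydrogenolysis (H2, Pd/C, EtOAc) should give 22 directly.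

3. Step 8. The amide base or the enolate may add in conjugate fashion to the doubly activated pyranone (at C6), leading to ring opening or oligomerisation instead of clean trifluoroacetylation. The fallback sets out from aldehyde 7 and returns at 11, uses no strong base and bypasses steps 6 and 7. Pinnick oxidation (NaClO2, NaH2PO4, 2‑methyl‑2‑butene, t‑BuOH/H2O) would give 5‑[3,5‑dimethoxy‑4‑(triisopropylsilyloxy)phenyl]‑4‑oxo‑4H‑pyran‑2‑carboxylic acid F10. Oxalyl chloride with catalytic DMF would convert it into 5‑[3,5‑dimethoxy‑4‑(triisopropylsilyloxy)phenyl]‑4‑oxo‑4H‑pyran‑2‑carbonyl chloride F11. Acylation of trimethylsilyldiazomethane with F11 at 0 °C (the diazo ketone stage of an Arndt–Eistert sequence) should give 11 after loss of the silyl group; the cold, short contact should limit dipolar addition to the pyranone double bonds.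

Further compounds
F1 | step 10 | 3,5‑dimethoxy‑4‑methylphenol (purchased) | Cc1c(OC)cc(O)cc1OC
F2 | step 10 | 1‑(6‑hydroxy‑2,4‑dimethoxy‑3‑methylphenyl)ethan‑1‑one | CC(=O)c1c(O)cc(OC)c(C)c1OC
F3 | step 10 | (E)‑3‑(dimethylamino)‑1‑(6‑hydroxy‑2,4‑dimethoxy‑3‑methylphenyl)prop‑2‑en‑1‑one | CN(C)/C=C/C(=O)c1c(O)cc(OC)c(C)c1OC
F4 | step 10 | 3‑iodo‑5,7‑dimethoxy‑6‑methyl‑4H‑chromen‑4‑one | COc1cc2occ(I)c(=O)c2c(OC)c1C
F5 | step 10 | 5,7‑dihydroxy‑3‑iodo‑6‑methyl‑4H‑chromen‑4‑one | Cc1c(O)cc2occ(I)c(=O)c2c1O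
F6 | step 10 | 5‑hydroxy‑3‑iodo‑6‑methyl‑7‑(triisopropylsilyloxy)‑4H‑chromen‑4‑one | Cc1c(O[Si](C(C)C)(C(C)C)C(C)C)cc2occ(I)c(=O)c2c1O
F7 | step 11 | 5,7‑dihydroxy‑3‑(4‑hydroxy‑3,5‑dimethoxyphenyl)‑6‑methyl‑4H‑chromen‑4‑one | COc1cc(-c2coc3cc(O)c(C)c(O)c3c2=O)cc(OC)c1O
F8 | step 11 | 7‑(benzyloxy)‑3‑[4‑(benzyloxy)‑3,5‑dimethoxyphenyl]‑5‑hydroxy‑6‑methyl‑4H‑chromen‑4‑one | COc1cc(-c2coc3cc(OCc4ccccc4)c(C)c(O)c3c2=O)cc(OC)c1OCc1ccccc1
F9 | step 11 | 7‑(benzyloxy)‑3‑[4‑(benzyloxy)‑3,5‑dimethoxyphenyl]‑5‑methoxy‑6‑methyl‑4H‑chromen‑4‑one | COc1cc(-c2coc3cc(OCc4ccccc4)c(C)c(OC)c3c2=O)cc(OC)c1OCc1ccccc1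
F10 | step 8 | 5‑[3,5‑dimethoxy‑4‑(triisopropylsilyloxy)phenyl]‑4‑oxo‑4H‑pyran‑2‑carboxylic acid | OC(=O)c1cc(=O)c(-c2cc(OC)c(O[Si](C(C)C)(C(C)C)C(C)C)c(OC)c2)co1
F11 | step 8 | 5‑[3,5‑dimethoxy‑4‑(triisopropylsilyloxy)phenyl]‑4‑oxo‑4H‑pyran‑2‑carbonyl chloride | ClC(=O)c1cc(=O)c(-c2cc(OC)c(O[Si](C(C)C)(C(C)C)C(C)C)c(OC)c2)co1
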